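**Plan**

- Target 25 is (2S)-7-hydroxy-2-(4-hydroxyphenyl)-6,8-diprenylchroman-4-one. The retrosynthesis cuts C2–C1' first (aryl addition to a chromone), then the one-carbon unit C2 with its O1–C2 and C2–C3 bonds (ring C), then C4–C4a (acetyl shift from O1), and last ring A at C8–C8a, C6–C7 and C4a–C8a.
- The feature that allows the key step is ring A: a pentasubstituted resorcinol with O1 on C8a, prenyl on C8, oxygen on C7, prenyl on C6, H on C5 and C4a open, whose two oxygens must differ. A vinylketene/silyl ynol ether benzannulation gives this pattern with O1 free and O7 silylated.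
- Forward: diazo enone 6 (from sulcatone, steps 1–3) and silyl ynol ether 13 (from ethynyltrimethylsilane and prenyl bromide, steps 4–6) are joined in step 7, which closes ring A. Ring C follows (steps 8–10, chromone 22), ring B is attached in step 11, and both silyl groups are removed in step 12.
- Stereochemistry: the only stereocentre, C2 (S), is set by the chiral rhodium catalyst in the 1,4-addition of arylboronic acid 23 to chromone 22. Base-free addition and buffered desilylation guard it against retro-oxa-Michael racemisation.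

Key step: step 7

Assumption: the (S)-configured biaryl bisphosphine is expected to give the 2S product, by analogy with the face selection of rhodium/(S)-biaryl bisphosphine catalysts on cyclic enones; if a first run shows the opposite sense, the (R)-ligand is used under the same conditions.

**Route**

Step 1
Reactants: 1 6-methylhept-5-en-2-one (sulcatone)
Product: 2 1-(dimethylamino)-7-methyloct-6-en-3-one
Conditions: LDA, THF, −78 °C; then CH2=NMe2+ I−, −78 °C → rt
Reagents that add atoms: N,N-dimethylmethyleneiminium iodide (Eschenmoser's salt), C=[N+](C)C.[I-]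
Why: The kinetic lithium enolate forms at the methyl group of the methyl ketone and adds to the preformed iminium ion (Mannich reaction), so the new carbon is placed on the unbranched side.

Step 2
Reactants: 2 1-(dimethylamino)-7-methyloct-6-en-3-one
Product: 4 7-methylocta-1,6-dien-3-one, via ammonium iodide 3 (not isolated)
Conditions: MeI, Et2O, rt; then NaHCO3 (aq), CH2Cl2, rt
Reagents that add atoms: iodomethane, CI (its methyl group is held only in intermediate 3 and leaves as trimethylamine)
Why: Quaternisation turns the dimethylamino group into a leaving group and mild base then effects E1cB β-elimination of the Mannich methiodide (Hofmann-type elimination) to the vinyl ketone, which should be used at once.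

Step 3
Reactants: 4 7-methylocta-1,6-dien-3-one
Product: 6 4-diazo-7-methylocta-1,6-dien-3-one, via trifluoroacetyl diketone 5 (not isolated)
Conditions: LiHMDS, THF, −78 °C (4 added slowly); CF3CO2CH2CF3, −78 °C; then 4-AcNHC6H4SO2N3, Et3N, H2O, MeCN, rt, dark
Reagents that add atoms: 4-acetamidobenzenesulfonyl azide, CC(=O)Nc1ccc(cc1)S(=O)(=O)N=[N+]=[N-]; 2,2,2-trifluoroethyl trifluoroacetate, O=C(OCC(F)(F)F)C(F)(F)F (its trifluoroacetyl group is held only in intermediate 5)
Why: In this detrifluoroacetylative (Regitz-type) diazo transfer the kinetic enolate at C4, the only enolisable position, is trifluoroacetylated in a Claisen condensation and the resulting 1,3-diketone accepts N2 from the sulfonyl azide with loss of the trifluoroacetyl group, a sequence suited to base-sensitive enones when the ketone is added slowly to excess base at −78 °C.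

Step 4
Reactants: 7 ethynyltrimethylsilane; 8 1-bromo-3-methylbut-2-ene (prenyl bromide)
Product: 9 trimethyl(5-methylhex-4-en-1-yn-1-yl)silane
Conditions: EtMgBr, THF, 0 → 40 °C; then CuBr·SMe2 (5 mol %), 8, THF, rt → 50 °C
Reagents that add atoms: none
Why: Copper-catalysed coupling of the alkynyl Grignard reagent with the allylic bromide should proceed at the primary carbon (SN2 rather than SN2′, since the γ-carbon is tertiary) and give the skipped enyne.

Step 5
Reactants: 9 trimethyl(5-methylhex-4-en-1-yn-1-yl)silane
Product: 10 5-methylhex-4-en-1-yne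
Conditions: K2CO3 (cat.), MeOH, rt; pentane extraction, careful distillation
Reagents that add atoms: none
Why: Methoxide-mediated protodesilylation of the alkynylsilane is fast at room temperature and leaves the skipped enyne untouched.

Step 6
Reactants: 10 5-methylhex-4-en-1-yne
Product: 13 triisopropyl[(5-methylhex-4-en-1-yn-1-yl)oxy]silane, via lithium acetylide 11 (not isolated), via lithium ynolate 12 (not isolated)
Conditions: LiHMDS, THF, −78 °C; t-BuOOLi (from anhydrous t-BuOOH, LiHMDS), −78 → 0 °C; then TIPSOTf, −78 → 0 °C; non-acidic work-up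
Reagents that add atoms: tert-butyl hydroperoxide, CC(C)(C)OO; triisopropylsilyl trifluoromethanesulfonate, CC(C)[Si](OS(=O)(=O)C(F)(F)F)(C(C)C)C(C)C; lithium bis(trimethylsilyl)amide, [Li]N([Si](C)(C)C)[Si](C)(C)C (its lithium is held only in intermediates 11 and 12)
Why: LiHMDS removes only the alkyne C–H (the doubly activated CH2 is far less acidic), the acetylide is oxidised at carbon by lithium tert-butyl peroxide to the ynolate (electrophilic oxygen transfer from a peroxide), and the bulky silyl triflate traps the ynolate on oxygen to give the silyl ynol ether.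

Step 7
Reactants: 6 4-diazo-7-methylocta-1,6-dien-3-one; 13 triisopropyl[(5-methylhex-4-en-1-yn-1-yl)oxy]silane
Product: 18 2,4-bis(3-methylbut-2-en-1-yl)-3-[(triisopropylsilyl)oxy]phenol, via vinylketene 14 (not isolated), via vinylcyclobutenone 15 (not isolated), via dienylketene 16 (not isolated), via cyclohexadienone 17 (not isolated)
Conditions: 6 (1.3 equiv), 13 (1.0 equiv), hν (254 nm, low-pressure Hg, quartz), degassed ClCH2CH2Cl, rt; then 80 °C, dark
Reagents that add atoms: none
Why: Irradiation expels N2 from 6 with migration of the vinyl group (photochemical Wolff rearrangement) to give vinylketene 14, which undergoes [2+2] cycloaddition with the electron-rich triple bond of 13 to form vinylcyclobutenone 15 and, in flavanone numbering, the C8–C8a and C6–C7 bonds. Reversible 4π electrocyclic opening of 15 gives dienylketene 16, whose E isomer closes ring A by thermal disrotatory 6π electrocyclisation between the ketene carbon and the vinyl terminus (C8a–C4a), and dienone 17 enolises to phenol 18. The closest known reaction type is the Danheiser benzannulation in its photo-Wolff form, in which diazo enones and silyl ynol ethers give resorcinol monosilyl ethers. No stereocentre is set: the quaternary carbon of 15 is racemic and is lost on ring opening. The step needs regiocontrol in the [2+2] event, which the polarisation of the ynol ether secures, since its nucleophilic prenyl-bearing carbon attacks the ketene carbonyl carbon and so places OTIPS meta to the new OH, between the two prenyl-bearing carbons. It also needs Wolff migration to outrun a 1,2-hydrogen shift of the keto carbene, which direct 254 nm excitation of the diazo ketone favours, and the thermal phase is run in the dark so that the o-prenylphenol is not exposed to UV light.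

Step 8
Reactants: 18 2,4-bis(3-methylbut-2-en-1-yl)-3-[(triisopropylsilyl)oxy]phenol
Product: 19 2,4-bis(3-methylbut-2-en-1-yl)-3-[(triisopropylsilyl)oxy]phenyl acetate
Conditions: Ac2O, Et3N, DMAP (cat.), CH2Cl2, rt
Reagents that add atoms: acetic anhydride, CC(=O)OC(C)=O
Why: DMAP-catalysed acyl transfer (Steglich-type O-acylation) should esterify the hindered phenol without touching the silyl ether or the prenyl groups.

Step 9
Reactants: 19 2,4-bis(3-methylbut-2-en-1-yl)-3-[(triisopropylsilyl)oxy]phenyl acetate
Product: 20 1-{2-hydroxy-3,5-bis(3-methylbut-2-en-1-yl)-4-[(triisopropylsilyl)oxy]phenyl}ethan-1-one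
Conditions: hν (254 nm, quartz), degassed cyclohexane (dilute), rt
Reagents that add atoms: none
Why: In the photo-Fries rearrangement the excited aryl ester cleaves at the ArO–acyl bond and the caged acetyl radical recombines at the only ring carbon ortho or para to oxygen that carries hydrogen (the future C4a), and the chelated o-hydroxy ketone formed is shielded from further photochemistry by excited-state proton transfer.

Step 10
Reactants: 20 1-{2-hydroxy-3,5-bis(3-methylbut-2-en-1-yl)-4-[(triisopropylsilyl)oxy]phenyl}ethan-1-one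
Product: 22 6,8-bis(3-methylbut-2-en-1-yl)-7-[(triisopropylsilyl)oxy]-4H-chromen-4-one, via enaminone 21 (not isolated)
Conditions: Me2NCH(OMe)2, toluene, 90 °C; then 2 M HCl (aq), CH2Cl2, rt
Reagents that add atoms: N,N-dimethylformamide dimethyl acetal, COC(OC)N(C)C
Why: Condensation of the methyl ketone with the amide acetal gives the enaminone, and acid promotes 6-endo conjugate addition of the 2'-hydroxyl followed by loss of dimethylamine (enaminone route to chromones), under conditions mild enough for the prenyl groups and the TIPS ether.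

Step 11
Reactants: 22 6,8-bis(3-methylbut-2-en-1-yl)-7-[(triisopropylsilyl)oxy]-4H-chromen-4-one; 23 {4-[(tert-butyldimethylsilyl)oxy]phenyl}boronic acid
Product: 24 (2S)-2-{4-[(tert-butyldimethylsilyl)oxy]phenyl}-6,8-bis(3-methylbut-2-en-1-yl)-7-[(triisopropylsilyl)oxy]-2,3-dihydro-4H-chromen-4-one
Conditions: [Rh(OH)(cod)]2 (cat.), (S)-MeO-F12-BIPHEP [(S)-2,2'-bis{bis(3,4,5-trifluorophenyl)phosphino}-6,6'-dimethoxybiphenyl] (cat.), 23 (3 equiv), toluene/H2O, 50 °C
Reagents that add atoms: none
Why: In this rhodium-catalysed asymmetric 1,4-addition (Hayashi–Miyaura reaction) the aryl–rhodium species inserts the chromone C2=C3 bond on the face left open by the chiral bisphosphine, which sets C2 as S, and water protonates the oxa-π-allyl rhodium; the electron-poor ligand speeds insertion into the deactivated chromone, no base is present that could open the product by retro-oxa-Michael reaction, and the trisubstituted prenyl alkenes should not insert.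

Step 12
Reactants: 24 (2S)-2-{4-[(tert-butyldimethylsilyl)oxy]phenyl}-6,8-bis(3-methylbut-2-en-1-yl)-7-[(triisopropylsilyl)oxy]-2,3-dihydro-4H-chromen-4-one
Product: 25 (2S)-7-hydroxy-2-(4-hydroxyphenyl)-6,8-bis(3-methylbut-2-en-1-yl)-2,3-dihydro-4H-chromen-4-one
Conditions: TBAF, AcOH (1:1, 2.5 equiv each), THF, 0 °C → rt
Reagents that add atoms: none
Why: Fluoride cleaves both aryl silyl ethers (Si–O cleavage driven by Si–F bond formation), and the acetic acid buffer keeps the medium from becoming basic enough for ring opening to the chalcone, so the C2 configuration should be kept.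

**Compound list**

1 | 6-methylhept-5-en-2-one (sulcatone) | CC(=O)CCC=C(C)C | starting material
2 | 1-(dimethylamino)-7-methyloct-6-en-3-one | CN(C)CCC(=O)CCC=C(C)C | intermediate
3 | N,N,N,7-tetramethyl-3-oxooct-6-en-1-aminium iodide | C[N+](C)(C)CCC(=O)CCC=C(C)C.[I-] | intermediate
4 | 7-methylocta-1,6-dien-3-one | C=CC(=O)CCC=C(C)C | intermediate
5 | 1,1,1-trifluoro-3-(3-methylbut-2-en-1-yl)hex-5-ene-2,4-dione | C=CC(=O)C(CC=C(C)C)C(=O)C(F)(F)F | intermediate
6 | 4-diazo-7-methylocta-1,6-dien-3-one | C=CC(=O)C(=[N+]=[N-])CC=C(C)C | intermediate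
7 | ethynyltrimethylsilane | C#C[Si](C)(C)C | starting material
8 | 1-bromo-3-methylbut-2-ene (prenyl bromide) | CC(C)=CCBr | starting material
9 | trimethyl(5-methylhex-4-en-1-yn-1-yl)silane | CC(C)=CCC#C[Si](C)(C)C | intermediate
10 | 5-methylhex-4-en-1-yne | C#CCC=C(C)C | intermediate
11 | (5-methylhex-4-en-1-yn-1-yl)lithium | [Li]C#CCC=C(C)C | intermediate
12 | lithium 5-methylhex-4-en-1-yn-1-olate | [Li+].[O-]C#CCC=C(C)C | intermediate
13 | triisopropyl[(5-methylhex-4-en-1-yn-1-yl)oxy]silane | CC(C)=CCC#CO[Si](C(C)C)(C(C)C)C(C)C | intermediate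
14 | 2-ethenyl-5-methylhexa-1,4-dien-1-one | C=CC(CC=C(C)C)=C=O | intermediate
15 | rac-4-ethenyl-2,4-bis(3-methylbut-2-en-1-yl)-3-[(triisopropylsilyl)oxy]cyclobut-2-en-1-one | O=C1C(CC=C(C)C)=C(O[Si](C(C)C)(C(C)C)C(C)C)C1(C=C)CC=C(C)C | intermediate
16 | (3E)-2,4-bis(3-methylbut-2-en-1-yl)-3-[(triisopropylsilyl)oxy]hexa-1,3,5-trien-1-one | O=C=C(CC=C(C)C)/C(O[Si](C(C)C)(C(C)C)C(C)C)=C(/CC=C(C)C)C=C | intermediate
17 | 2,4-bis(3-methylbut-2-en-1-yl)-3-[(triisopropylsilyl)oxy]cyclohexa-2,4-dien-1-one | O=C1CC=C(CC=C(C)C)C(O[Si](C(C)C)(C(C)C)C(C)C)=C1CC=C(C)C | intermediate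
18 | 2,4-bis(3-methylbut-2-en-1-yl)-3-[(triisopropylsilyl)oxy]phenol | CC(C)=CCc1ccc(O)c(CC=C(C)C)c1O[Si](C(C)C)(C(C)C)C(C)C | intermediate
19 | 2,4-bis(3-methylbut-2-en-1-yl)-3-[(triisopropylsilyl)oxy]phenyl acetate | CC(=O)Oc1ccc(CC=C(C)C)c(O[Si](C(C)C)(C(C)C)C(C)C)c1CC=C(C)C | intermediate
20 | 1-{2-hydroxy-3,5-bis(3-methylbut-2-en-1-yl)-4-[(triisopropylsilyl)oxy]phenyl}ethan-1-one | CC(=O)c1cc(CC=C(C)C)c(O[Si](C(C)C)(C(C)C)C(C)C)c(CC=C(C)C)c1O | intermediate
21 | (2E)-3-(dimethylamino)-1-{2-hydroxy-3,5-bis(3-methylbut-2-en-1-yl)-4-[(triisopropylsilyl)oxy]phenyl}prop-2-en-1-one | CN(C)/C=C/C(=O)c1cc(CC=C(C)C)c(O[Si](C(C)C)(C(C)C)C(C)C)c(CC=C(C)C)c1O | intermediate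
22 | 6,8-bis(3-methylbut-2-en-1-yl)-7-[(triisopropylsilyl)oxy]-4H-chromen-4-one | O=c1ccoc2c(CC=C(C)C)c(O[Si](C(C)C)(C(C)C)C(C)C)c(CC=C(C)C)cc12 | intermediate
23 | {4-[(tert-butyldimethylsilyl)oxy]phenyl}boronic acid | CC(C)(C)[Si](C)(C)Oc1ccc(B(O)O)cc1 | starting material
24 | (2S)-2-{4-[(tert-butyldimethylsilyl)oxy]phenyl}-6,8-bis(3-methylbut-2-en-1-yl)-7-[(triisopropylsilyl)oxy]-2,3-dihydro-4H-chromen-4-one | CC(C)=CCc1cc2c(c(CC=C(C)C)c1O[Si](C(C)C)(C(C)C)C(C)C)O[C@H](c1ccc(O[Si](C)(C)C(C)(C)C)cc1)CC2=O | intermediate
25 | (2S)-7-hydroxy-2-(4-hydroxyphenyl)-6,8-bis(3-methylbut-2-en-1-yl)-2,3-dihydro-4H-chromen-4-one | CC(C)=CCc1cc2c(c(CC=C(C)C)c1O)O[C@H](c1ccc(O)cc1)CC2=O | target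

**Count**

Total steps: 12. Longest linear sequence: 9 steps (1–3 then 7–12 from sulcatone; equally 4–12 from ethynyltrimethylsilane).

**Steps most likely to fail**

Step 7 (key step). The acyclic α-alkyl diazo ketone may react in part from its s-E conformer, where the keto carbene undergoes a 1,2-hydrogen shift to a cross-conjugated trienone instead of Wolff migration. Prolonged 254 nm irradiation may also degrade the ynol ether or dimerise the ketene. The fallback makes the same vinylketene thermally, without light or carbene. It sets out from prenyl bromide 8: the dianion of but-3-enoic acid (2 LDA, THF, −78 °C) should be alkylated at the α-carbon by 8 to give 2-ethenyl-5-methylhex-4-enoic acid F1. Oxalyl chloride with catalytic DMF should convert it into 2-ethenyl-5-methylhex-4-enoyl chloride F2. Slow addition of Et3N to F2 and ynol ether 13 in toluene at rt should generate vinylketene 14 by dehydrochlorination, which is trapped as cyclobutenone 15. Heating at 80–110 °C should then carry 15 through 16 and 17, and the route is rejoined at phenol 18.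

Step 9 (photo-Fries shift). The acetyl/phenoxyl radical pair may escape the solvent cage and return phenol 18, whose o-prenyl group can add the excited phenol O–H across the alkene under UV light, so mass balance may be poor. The fallback installs the carbon ortho to the hydroxyl by chelation-controlled chemistry in the dark. It sets out from phenol 18: ortho-formylation with MgCl2, Et3N and paraformaldehyde in MeCN at reflux (Casnati–Skattebøl formylation) should give 2-hydroxy-3,5-bis(3-methylbut-2-en-1-yl)-4-[(triisopropylsilyl)oxy]benzaldehyde F3. Excess MeMgBr in THF at 0 °C should give 2-(1-hydroxyethyl)-4,6-bis(3-methylbut-2-en-1-yl)-5-[(triisopropylsilyl)oxy]phenol F4. Oxidation of the benzylic alcohol with activated MnO2 in CH2Cl2 should give the ketone, and the route is rejoined at acetophenone 20.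

Step 11 (asymmetric aryl addition). Insertion into the electron-rich, donor-substituted chromone may be slow enough for protodeboronation of 23 to dominate, and reversible ring opening at elevated temperature could erode the enantiomeric purity. The fallback closes the O1–C2 bond instead of the C2–aryl bond and obtains the enantiomer by resolution. It sets out from acetophenone 20: pyrrolidine-promoted condensation with 4-[(tert-butyldimethylsilyl)oxy]benzaldehyde in EtOH at 60 °C should give (2E)-3-{4-[(tert-butyldimethylsilyl)oxy]phenyl}-1-{2-hydroxy-3,5-bis(3-methylbut-2-en-1-yl)-4-[(triisopropylsilyl)oxy]phenyl}prop-2-en-1-one F5. This chalcone should close in the same pot by oxa-Michael addition to rac-2-{4-[(tert-butyldimethylsilyl)oxy]phenyl}-6,8-bis(3-methylbut-2-en-1-yl)-7-[(triisopropylsilyl)oxy]-2,3-dihydro-4H-chromen-4-one F6. Preparative HPLC on a polysaccharide chiral stationary phase should separate the enantiomers, and the route is rejoined at 24. The (2R)-2-{4-[(tert-butyldimethylsilyl)oxy]phenyl}-6,8-bis(3-methylbut-2-en-1-yl)-7-[(triisopropylsilyl)oxy]-2,3-dihydro-4H-chromen-4-one F7 is re-equilibrated with pyrrolidine through F5 and recycled.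

**Further compounds**

F1 | step 7 | 2-ethenyl-5-methylhex-4-enoic acid | C=CC(CC=C(C)C)C(=O)O
F2 | step 7 | 2-ethenyl-5-methylhex-4-enoyl chloride | C=CC(CC=C(C)C)C(=O)Cl
F3 | step 9 | 2-hydroxy-3,5-bis(3-methylbut-2-en-1-yl)-4-[(triisopropylsilyl)oxy]benzaldehyde | O=Cc1cc(CC=C(C)C)c(O[Si](C(C)C)(C(C)C)C(C)C)c(CC=C(C)C)c1O
F4 | step 9 | 2-(1-hydroxyethyl)-4,6-bis(3-methylbut-2-en-1-yl)-5-[(triisopropylsilyl)oxy]phenol | CC(O)c1cc(CC=C(C)C)c(O[Si](C(C)C)(C(C)C)C(C)C)c(CC=C(C)C)c1O
F5 | step 11 | (2E)-3-{4-[(tert-butyldimethylsilyl)oxy]phenyl}-1-{2-hydroxy-3,5-bis(3-methylbut-2-en-1-yl)-4-[(triisopropylsilyl)oxy]phenyl}prop-2-en-1-one | CC(C)=CCc1cc(C(=O)/C=C/c2ccc(O[Si](C)(C)C(C)(C)C)cc2)c(O)c(CC=C(C)C)c1O[Si](C(C)C)(C(C)C)C(C)C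
F6 | step 11 | rac-2-{4-[(tert-butyldimethylsilyl)oxy]phenyl}-6,8-bis(3-methylbut-2-en-1-yl)-7-[(triisopropylsilyl)oxy]-2,3-dihydro-4H-chromen-4-one | CC(C)=CCc1cc2c(c(CC=C(C)C)c1O[Si](C(C)C)(C(C)C)C(C)C)OC(c1ccc(O[Si](C)(C)C(C)(C)C)cc1)CC2=O
F7 | step 11 | (2R)-2-{4-[(tert-butyldimethylsilyl)oxy]phenyl}-6,8-bis(3-methylbut-2-en-1-yl)-7-[(triisopropylsilyl)oxy]-2,3-dihydro-4H-chromen-4-one | CC(C)=CCc1cc2c(c(CC=C(C)C)c1O[Si](C(C)C)(C(C)C)C(C)C)O[C@@H](c1ccc(O[Si](C)(C)C(C)(C)C)cc1)CC2=O
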